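## Structural features

The target is a flavonol. Benzene ring A (C4a to C8a) is fused to the 4-pyranone ring C (O1, C2, C3, C4), and the 4-hydroxyphenyl ring B is attached to C2 by a single C–C bond. Ring A carries hydroxyl groups at C5 and C7 and, at C8, a 2-methylbut-3-en-2-yl group whose quaternary carbon lies between C8a–O1 and the C7 hydroxyl. Ring C carries the C3 hydroxyl next to the C4 carbonyl. The target has no stereocentre and no stereogenic double bond, so configuration matters only in intermediates and is erased again. The fragile parts are the terminal vinyl group, the electron-rich C6–H position of ring A, and the 3-hydroxy-4-pyranone. The vinyl group rules out hydrogenolysis and free halogen and can close onto the C7 phenol under acid; the 3-hydroxy-4-pyranone binds Lewis acids and is air-sensitive in base. The real difficulty is twofold: to place the quaternary benzylic carbon at C8 and not at C6, and to bring ring C to the 3-hydroxy-4-pyranone level with reagents that leave the vinyl group alone. The key step uses the fact that the array O1–C2–C3(OH)–C4(=O) of ring C is a constitutional isomer of the oxirane of a 2-benzylidene-1-benzofuran-3-one: moving O1 from the spiro carbon to the benzylic carbon turns the five-membered ring into ring C.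

## Logic of the disconnections

**14 back to 13.** The three O–CH2Ph bonds at O5, O7 and O4' are cut. Free phenols would quench the base and the Lewis acid of the earlier steps, and benzyl ethers are inert to carbonate, hydroxide, peroxide and BF3·OEt2. The C3 hydroxyl of 13 needs no protection because it is created free. The forward step must remove benzyl without hydrogen and without warm acid, because of the vinyl group next to O7.

**13 back to 11 (through 12).** The O1–C2 bond of ring C is cut and O1 is returned to the neighbouring carbon, which becomes the spiro carbon of a five-membered ring. This trades the oxidised pyranone for a skeleton that aldol chemistry builds, with the C3 oxygen already present as the oxirane oxygen. The forward step must ionise the oxirane at the benzylic carbon only, move O1 and not the acyl carbon, and spare the vinyl group.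

**11 back to 10.** The two C–O bonds of the oxirane are cut. The enone is the only electron-poor alkene in 10, so a nucleophilic oxidant distinguishes it from the vinyl group. The forward step must add hydroperoxide to a donor-substituted enone; its stereochemical outcome is irrelevant.

**10 back to 8 and 9.** The exocyclic C=C bond is cut. This is the convergent point where ring B enters as a purchased building block. The forward condensation must only avoid self-condensation of 8; the Z geometry is the thermodynamic one and is not critical.

**8 back to 5 (through 7 and 6).** The O1–CH2 bond of the five-membered ring is cut and the methylene is returned to a methyl ketone. This leads to a plain ortho-hydroxy aryl methyl ketone. The forward step must put a leaving group on the methyl carbon only. Free bromine or a bromide-transfer salt would also attack the vinyl group and C5 of ring A, so the halogen is delivered to a silyl enol ether at low temperature.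

**5 back to 4.** The O4–benzyl and O6–benzyl bonds are cut. The only hydroxyl left free in 5 is the one that must become O1, next to the quaternary carbon. The forward step must distinguish three hydroxyls: the 4-OH is the most acidic, the 6-OH is the unhindered one of the two ortho hydroxyls, and the 2-OH is chelated and shielded.

**4 back to 3.** The bond between ring carbon C3 and the quaternary carbon is cut in the sense of a retro-Claisen rearrangement, giving a prenyl ether on O4. The sigmatropic shift turns a primary ether into the fully substituted benzylic carbon. In 3 the two ortho carbons are equivalent by symmetry and the para carbon carries the acetyl group, so only one constitution can result. A prenyl ether on the oxygen next to the acetyl group of a fully etherified ketone was rejected: there the para carbon is free, and the ortho dienone could pass on by a Cope shift to a normal prenyl group at the future C6. The forward step must let the dienone tautomerise and must be stopped before the new ortho-allyl phenol reacts further.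

**3 back to 1 and 2.** The O4–CH2 bond is cut. The 4-OH of 1 is the only hydroxyl outside the hydrogen bond to the carbonyl and the most acidic one, so one equivalent of weak base should address it. The forward step must favour O- over C-alkylation and stop at mono-alkylation.

## Other disconnections considered

**Alternative 1:** The cut is at the quaternary carbon itself. The C–CH3 and C–vinyl bonds of phenol A3 are disconnected back to aryl methyl ketone A1, the tert-butyl carbonate of a bis-MOM phloroacetophenone.

- **Forward key step:** CH3MgBr would add to the acetyl group of A1. The tertiary alkoxide would take over the carbonate from the neighbouring phenol oxygen, loss of tert-butyl carbonate would give ortho-quinone methide A2, and CH2=CHMgBr would add to its exocyclic carbon to give A3.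
- **In favour:** Both C–C bonds of the difficult carbon are made in one flask below room temperature. The position of the side chain is dictated by the position of the acetyl group, and no free phenol next to the new group is ever heated. On certainty of regiochemistry and thermal mildness this is the equal of step 2 or better.
- **Against:** A2 has two methyl groups on its exocyclic carbon, so a 1,5-hydrogen shift to a 2-isopropenylphenol and deprotonation by the basic Grignard reagent compete with addition at a fully substituted terminus. The acetyl carbon that would have become C4 is consumed, so an acyl group must be put back between the hydroxyl and a MOM ether of A3. MOM ethers would not survive BF3·OEt2, so a base-only ring C synthesis would have to follow.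
- **Comparison:** Structurally it solves only the side chain, whereas the chosen plan gets the side chain from a prenyl ether and spends its key step on ring C. Mechanistically it replaces a pericyclic shift by polar addition to a reactive intermediate, each with its own escape path. In step count it is longer: protection, carbonate formation, the key step and re-acylation are needed before ring C is begun, while the chosen plan reaches the corresponding stage, 5, in three steps.

**Alternative 2:** The cut is the C3–C4 bond of ring C. It leads from dihydroflavonol A5 to dialdehyde A4, in which the ring A aldehyde and an α-aryl-α-aryloxy acetaldehyde are tied together through O1.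

- **Forward key step:** A thiazolium-derived carbene (with Et3N) would add to the ring A aldehyde. The resulting acyl anion equivalent would attack the aliphatic aldehyde in a 6-exo-trig closure, and release of the carbene would give acyloin A5. Dehydrogenation across C2–C3 and removal of MOM would follow.
- **In favour:** The C3–OH/C4=O pattern is made directly with a catalyst and a weak base. No peroxide, halogen or Lewis acid meets the vinyl group before the end, and the diastereomer mixture is harmless because C2 and C3 become sp2. On chemoselectivity toward the vinyl group it is the equal of the chosen plan, and it closes ring C by a catalytic C–C bond formation, which is a point in its favour.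
- **Against:** The ring A aldehyde of A4 is flanked by two oxygen substituents and is electron-rich, so carbene addition there should be slow. The aliphatic aldehyde is the more electrophilic and may become the acyl donor, which would give the regioisomeric acyloin. Its α-hydrogen is acidic enough for β-elimination of the ring A phenoxide. A4 itself requires alkylation of a phenol shielded by the quaternary carbon with a secondary benzylic electrophile.
- **Comparison:** Both plans close ring C late, this one by C3–C4 and the chosen one by O1–C2. Umpolung at a hindered aldehyde stands against a cationic oxygen shift driven by formation of the aromatic pyranone. The sequence (side-chain phenol, formylation, O-alkylation, adjustment to the aldehyde, benzoin, oxidation, deprotection) is longer than eight steps. The final acid treatment exposes the side chain about as much as BCl3 does, an equal point.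

**Alternative 3:** The cut removes two bonds of ring A at once, O–C8a and C4–C4a of ynone A9. This gives aryne A8 (from silyl triflate A6) and arylpropiolic acid A7.

- **Forward key step:** CsF would remove the silyl group of A6 and loss of triflate would give A8. The carboxylate oxygen of A7 would add at C8a, and the aryl anion at C4a would attack the acyl carbon, so that the aryne is inserted into the C–O bond of the acid and A9 results.
- **In favour:** One operation under fluoride joins ring A, the three-carbon unit and ring B. A9 can close 6-endo to a flavone or 5-exo to an aurone, which could even enter step 6 of the chosen route. In convergence it is better than the chosen plan.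
- **Against:** The MOM ether next to C4a directs the nucleophile to C8a as required, but the tert-alkyl group next to C8a hinders that same carbon, so the two controlling elements oppose each other. A6 is a hexasubstituted benzene that already contains the side chain, so the quaternary carbon problem is moved and not solved. A7 is prone to decarboxylation and to simple O-arylation. After the key step C3 still lacks its oxygen.
- **Comparison:** It is structurally more convergent, which is named as the better point. Its regiochemistry is less secure than in the chosen plan, where the pattern of ring A is fixed from step 3 on. The sequence (side-chain phenol, ortho-silylation and triflation, insertion, cyclisation, C3 hydroxylation, deprotection) exceeds eight steps.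

Key step: step 7

Assumption: the target has no stereocentre, so racemic intermediates suffice; the oxirane of 11 is drawn with the relative configuration that follows from the Z alkene, and its epimer would serve equally.

## Route

Step 1
Reactants: 1 1-(2,4,6-trihydroxyphenyl)ethan-1-one; 2 1-bromo-3-methylbut-2-ene
Product: 3 1-[2,6-dihydroxy-4-(3-methylbut-2-en-1-yloxy)phenyl]ethan-1-one
Conditions: K2CO3 (1.05 equiv), 2 (1.0 equiv), acetone, reflux
Reagents that add atoms: none
Why: Williamson ether synthesis; with one equivalent of weak base the phenoxide forms at the 4-OH, the most acidic hydroxyl and the only one not hydrogen-bonded to the carbonyl, an aprotic solvent favours O- over C-alkylation, and the limiting amount of 2 restrains double alkylation.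

Step 2
Reactants: 3 1-[2,6-dihydroxy-4-(3-methylbut-2-en-1-yloxy)phenyl]ethan-1-one
Product: 4 1-[2,4,6-trihydroxy-3-(2-methylbut-3-en-2-yl)phenyl]ethan-1-one
Conditions: PhNEt2, 190 °C, Ar, sealed vessel, stopped at full conversion
Reagents that add atoms: none
Why: Aromatic Claisen rearrangement ([3,3]-sigmatropic shift); allylic inversion delivers the tertiary carbon of the prenyl group to the ring and creates the quaternary centre, the two ortho carbons of 3 are equivalent and the para carbon is blocked by the acetyl group so only one constitution can form, and the dienone should tautomerise at once to the phenol; no stereocentre arises.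

Step 3
Reactants: 4 1-[2,4,6-trihydroxy-3-(2-methylbut-3-en-2-yl)phenyl]ethan-1-one
Product: 5 1-[4,6-bis(benzyloxy)-2-hydroxy-3-(2-methylbut-3-en-2-yl)phenyl]ethan-1-one
Conditions: BnBr (2.1 equiv), K2CO3, DMF, rt
Reagents that add atoms: benzyl bromide, BrCc1ccccc1
Why: Williamson etherification under weak base; the 4-OH is the most acidic and free of hydrogen bonding, the 6-OH is the unhindered one of the two ortho hydroxyls, and the 2-OH, shielded by the quaternary carbon and held in the hydrogen bond to the acetyl group, should remain free.

Step 4
Reactants: 5 1-[4,6-bis(benzyloxy)-2-hydroxy-3-(2-methylbut-3-en-2-yl)phenyl]ethan-1-one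
Product: 8 4,6-bis(benzyloxy)-7-(2-methylbut-3-en-2-yl)-1-benzofuran-3(2H)-one, via bis(trimethylsilyl) enol ether 6 (not isolated), via silylated bromo ketone 7 (not isolated)
Conditions: TMSOTf, Et3N, CH2Cl2, 0 °C; then NBS (1.0 equiv), THF, −78 °C; then K2CO3, MeOH–THF, 0 °C to rt
Reagents that add atoms: trimethylsilyl trifluoromethanesulfonate, C[Si](C)(C)OS(=O)(=O)C(F)(F)F (silicon of 6 and 7); N-bromosuccinimide, O=C1CCC(=O)N1Br (bromine of 7)
Why: Soft enolisation gives the silyl enol ether and caps the phenol; the enol ether is far more nucleophilic toward NBS at −78 °C than the vinyl group or C5 of ring A, so bromine should go only to the methyl carbon, and methanolic carbonate then frees the phenoxide, which displaces bromide in a 5-exo-tet intramolecular Williamson closure.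

Step 5
Reactants: 8 4,6-bis(benzyloxy)-7-(2-methylbut-3-en-2-yl)-1-benzofuran-3(2H)-one; 9 4-(benzyloxy)benzaldehyde
Product: 10 (2Z)-4,6-bis(benzyloxy)-2-{[4-(benzyloxy)phenyl]methylidene}-7-(2-methylbut-3-en-2-yl)-1-benzofuran-3(2H)-one
Conditions: KOH (aq), MeOH–THF, 60 °C, Ar
Reagents that add atoms: none
Why: Aldol condensation (Claisen–Schmidt type) of the C2 methylene of 8 with the non-enolisable aldehyde 9, followed by E1cB loss of water; the Z alkene, with the aryl group on the side of O1 and away from the C3 carbonyl, is the thermodynamic isomer.

Step 6
Reactants: 10 (2Z)-4,6-bis(benzyloxy)-2-{[4-(benzyloxy)phenyl]methylidene}-7-(2-methylbut-3-en-2-yl)-1-benzofuran-3(2H)-one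
Product: 11 rac-(2R,3'R)-4,6-bis(benzyloxy)-3'-[4-(benzyloxy)phenyl]-7-(2-methylbut-3-en-2-yl)-3H-spiro[1-benzofuran-2,2'-oxiran]-3-one (aryl group cis to O1 on the oxirane)
Conditions: 30% aq H2O2, 2 M aq NaOH, MeOH–THF, 0 °C to rt
Reagents that add atoms: hydrogen peroxide, OO
Why: Weitz–Scheffer epoxidation; hydroperoxide adds to the benzylic β-carbon of the enone and the enolate closes on oxygen with loss of hydroxide, while the isolated vinyl group is not an acceptor. The two stereocentres are set relative to each other by the alkene geometry if closure is faster than C–C rotation, and since both vanish in step 7 a diastereomer mixture would serve as well.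

Step 7
Reactants: 11 rac-(2R,3'R)-4,6-bis(benzyloxy)-3'-[4-(benzyloxy)phenyl]-7-(2-methylbut-3-en-2-yl)-3H-spiro[1-benzofuran-2,2'-oxiran]-3-one
Product: 13 5,7-bis(benzyloxy)-2-[4-(benzyloxy)phenyl]-3-hydroxy-8-(2-methylbut-3-en-2-yl)-4H-chromen-4-one, via chromane-3,4-dione tautomer 12 (not isolated)
Conditions: BF3·OEt2 (1.2 equiv), CH2Cl2, −40 to 0 °C; aq NaHCO3
Reagents that add atoms: none
Why: BF3 binds the oxirane oxygen and the C–O bond at the benzylic carbon should ionise, because the 4-benzyloxyphenyl group stabilises that cation as a quinone-methide-type oxocarbenium ion while the spiro carbon is deactivated by the adjacent C3 carbonyl. The boron-bound alkoxide on the spiro carbon then collapses to a carbonyl as O1 leaves that carbon and bonds to the benzylic carbon; this may run as a 1,2-shift of O1 through a bridged oxonium ion or stepwise through the ring-opened phenoxide and a diketone cation, and both paths lead to dione 12. In the stepwise picture ring C closes in the 6-exo-trig mode (phenoxide oxygen onto the exocyclic carbon of the quinone-methide form); in the concerted picture it is a one-atom ring expansion. Enolisation of 12 to the aromatic, hydrogen-bonded 3-hydroxy-4-pyranone 13 removes the only stereocentre and makes the six-membered product the thermodynamic sink, so no stereocontrol is needed. The closest known reaction types are the Auwers ring expansion of aurone dibromides to flavonols and the Lewis-acid semipinacol rearrangement of α,β-epoxy ketones. Three selectivities are needed: ionisation at the benzylic and not the spiro C–O bond (secured by the para-alkoxy aryl group), migration of O1 and not of the C3 acyl carbon, which would lead to a 3-aryl-4-hydroxycoumarin skeleton (favoured by the lone pair on O1 and by opening of the strained spiro acylal), and no attack on the vinyl group (no external electrophile is present and the cation is quenched internally at low temperature). Benzyl ethers are kept because they do not ionise under BF3·OEt2 at this temperature.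

Step 8
Reactants: 13 5,7-bis(benzyloxy)-2-[4-(benzyloxy)phenyl]-3-hydroxy-8-(2-methylbut-3-en-2-yl)-4H-chromen-4-one
Product: 14 3,5,7-trihydroxy-2-(4-hydroxyphenyl)-8-(2-methylbut-3-en-2-yl)-4H-chromen-4-one
Conditions: BCl3 (6 equiv), C6HMe5 (9 equiv), CH2Cl2, −78 °C; MeOH quench at −78 °C, then aq NaHCO3
Reagents that add atoms: none
Why: Lewis-acid cleavage of aryl benzyl ethers; the benzyl cations are taken up irreversibly by pentamethylbenzene in a Friedel–Crafts reaction, so neither ring A nor the vinyl group should be benzylated, and at −78 °C the monosubstituted alkene should be neither protonated nor chlorinated; the cold quench limits the time the free 7-OH and the vinyl group spend together in acid.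

## Compound list

1 | 1-(2,4,6-trihydroxyphenyl)ethan-1-one | CC(=O)c1c(O)cc(O)cc1O | starting material
2 | 1-bromo-3-methylbut-2-ene | CC(C)=CCBr | starting material
3 | 1-[2,6-dihydroxy-4-(3-methylbut-2-en-1-yloxy)phenyl]ethan-1-one | CC(=O)c1c(O)cc(OCC=C(C)C)cc1O | intermediate
4 | 1-[2,4,6-trihydroxy-3-(2-methylbut-3-en-2-yl)phenyl]ethan-1-one | CC(=O)c1c(O)cc(O)c(C(C)(C)C=C)c1O | intermediate
5 | 1-[4,6-bis(benzyloxy)-2-hydroxy-3-(2-methylbut-3-en-2-yl)phenyl]ethan-1-one | CC(=O)c1c(O)c(C(C)(C)C=C)c(OCc2ccccc2)cc1OCc1ccccc1 | intermediate
6 | {[1-{4,6-bis(benzyloxy)-3-(2-methylbut-3-en-2-yl)-2-[(trimethylsilyl)oxy]phenyl}ethenyl]oxy}(trimethyl)silane | C=C(O[Si](C)(C)C)c1c(O[Si](C)(C)C)c(C(C)(C)C=C)c(OCc2ccccc2)cc1OCc1ccccc1 | intermediate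
7 | 2-bromo-1-{4,6-bis(benzyloxy)-3-(2-methylbut-3-en-2-yl)-2-[(trimethylsilyl)oxy]phenyl}ethan-1-one | O=C(CBr)c1c(O[Si](C)(C)C)c(C(C)(C)C=C)c(OCc2ccccc2)cc1OCc1ccccc1 | intermediate
8 | 4,6-bis(benzyloxy)-7-(2-methylbut-3-en-2-yl)-1-benzofuran-3(2H)-one | O=C1COc2c1c(OCc1ccccc1)cc(OCc1ccccc1)c2C(C)(C)C=C | intermediate
9 | 4-(benzyloxy)benzaldehyde | O=Cc1ccc(OCc2ccccc2)cc1 | starting material
10 | (2Z)-4,6-bis(benzyloxy)-2-{[4-(benzyloxy)phenyl]methylidene}-7-(2-methylbut-3-en-2-yl)-1-benzofuran-3(2H)-one | O=C1/C(=C/c2ccc(OCc3ccccc3)cc2)Oc2c1c(OCc1ccccc1)cc(OCc1ccccc1)c2C(C)(C)C=C | intermediate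
11 | rac-(2R,3'R)-4,6-bis(benzyloxy)-3'-[4-(benzyloxy)phenyl]-7-(2-methylbut-3-en-2-yl)-3H-spiro[1-benzofuran-2,2'-oxiran]-3-one (the SMILES shows the (2S,3'S) enantiomer of the racemate) | O=C1c2c(OCc3ccccc3)cc(OCc3ccccc3)c(C(C)(C)C=C)c2O[C@]14O[C@H]4c1ccc(OCc2ccccc2)cc1 | intermediate
12 | 5,7-bis(benzyloxy)-2-[4-(benzyloxy)phenyl]-8-(2-methylbut-3-en-2-yl)chromane-3,4-dione (racemic at C2) | O=C1C(=O)c2c(OCc3ccccc3)cc(OCc3ccccc3)c(C(C)(C)C=C)c2OC1c1ccc(OCc2ccccc2)cc1 | intermediate
13 | 5,7-bis(benzyloxy)-2-[4-(benzyloxy)phenyl]-3-hydroxy-8-(2-methylbut-3-en-2-yl)-4H-chromen-4-one | C=CC(C)(C)c1c(OCc2ccccc2)cc(OCc2ccccc2)c2c(=O)c(O)c(-c3ccc(OCc4ccccc4)cc3)oc12 | intermediate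
14 | 3,5,7-trihydroxy-2-(4-hydroxyphenyl)-8-(2-methylbut-3-en-2-yl)-4H-chromen-4-one | C=CC(C)(C)c1c(O)cc(O)c2c(=O)c(O)c(-c3ccc(O)cc3)oc12 | target

## Step count and least certain steps

Total: 8 steps. Longest linear sequence: 8 steps, from 1 to 14; 2 and 9 are purchased and enter in steps 1 and 5.

**Step 7 (key step).** The most likely failure is migration of the C3 acyl carbon in place of O1, or capture of the benzylic cation by fluoride or water followed by return to the five-membered ring. Both groups on the spiro carbon can align with the vacant orbital, and the stabilised cation is long-lived. The fallback sets out from 5 and 9. A Claisen–Schmidt condensation (KOH, EtOH–THF, rt) should give (2E)-1-[4,6-bis(benzyloxy)-2-hydroxy-3-(2-methylbut-3-en-2-yl)phenyl]-3-[4-(benzyloxy)phenyl]prop-2-en-1-one F1. Algar–Flynn–Oyamada oxidative cyclisation (30% aq H2O2, NaOH, MeOH–THF, 0 °C to rt) should then close ring C directly, and the route is rejoined at 13. Any 10 formed alongside would re-enter at step 6.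

**Step 1.** C-alkylation of the ambident phloroglucinol anion and double alkylation may compete, because ring carbons C3 and C5 of the phenoxide are nucleophilic. The fallback sets out from 1 and uses Mitsunobu etherification with 3-methylbut-2-en-1-ol (PPh3, diisopropyl azodicarboxylate, THF, 0 °C). There the most acidic, non-chelated 4-OH acts as the pronucleophile under neutral conditions and carbon alkylation is not expected. The route is rejoined at 3; no new compound is made (F0).

**Step 2.** Onward isomerisation of the new ortho-allyl phenol may occur: shift of the double bond by the abnormal Claisen path, ring closure of the 4-OH onto the vinyl group, or thermal loss of the prenyl group. The cause is that the non-chelated 4-OH stays next to the vinyl group at 190 °C. The fallback sets out from 3 and rearranges a capped substrate. Heating with N,O-bis(trimethylsilyl)acetamide in PhNEt2 should first give 1-{4-[(3-methylbut-2-en-1-yl)oxy]-2,6-bis[(trimethylsilyl)oxy]phenyl}ethan-1-one F2. After the sigmatropic shift the new phenol should be captured as 1-{3-(2-methylbut-3-en-2-yl)-2,4,6-tris[(trimethylsilyl)oxy]phenyl}ethan-1-one F3. Methanolysis (K2CO3, MeOH, 0 °C) rejoins the route at 4.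

**Step 3.** Benzylation of the wrong ortho hydroxyl, or of all three, may occur, because the differentiation of the 2-OH from the 6-OH rests on shielding by the quaternary carbon alone. A wrong choice would later place the side chain at C6. The fallback sets out from 3 and changes the order of events:

- Mono-benzylation (BnBr 1.05 equiv, K2CO3, acetone) of one of the two equivalent hydroxyls should give 1-[2-(benzyloxy)-6-hydroxy-4-(3-methylbut-2-en-1-yloxy)phenyl]ethan-1-one F4.
- Claisen rearrangement (PhNEt2, 190 °C) should be steered by the bond fixation of the remaining chelate to the carbon between the chelated hydroxyl and the ether oxygen, giving 1-[6-(benzyloxy)-2,4-dihydroxy-3-(2-methylbut-3-en-2-yl)phenyl]ethan-1-one F5.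
- Benzylation of the non-chelated 4-OH (BnBr, K2CO3, DMF) rejoins the route at 5, with the free hydroxyl fixed beyond doubt at the cost of one step.

**Step 4.** Electrophilic bromination at C5 of ring A, or a second halogenation after closure, may occur if silylation of the hindered, chelated phenol and of the ketone is incomplete. The fallback sets out from 5 and uses a halogen-free oxidative cyclisation with PhI(OAc)2 and KOH in MeOH (0 °C to rt). The enolate is activated at carbon by trivalent iodine and the neighbouring phenoxide displaces iodobenzene. The route is rejoined at 8; no new compound is made (F0).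

**Step 8.** Acid-induced closure of the freed O7 onto the vinyl group, or addition of HCl to the vinyl group, may occur during the quench, when a protic acid, the C7 oxygen and the alkene are together. The fallback sets out from 13 and replaces Lewis-acid cleavage by palladium-catalysed silane reduction (PdCl2 cat., Et3SiH, Et3N, CH2Cl2, rt), a method reported to spare alkenes. It should give 3-hydroxy-8-(2-methylbut-3-en-2-yl)-5,7-bis[(triethylsilyl)oxy]-2-{4-[(triethylsilyl)oxy]phenyl}-4H-chromen-4-one F6. Buffered fluoride (Bu4NF, AcOH, THF, 0 °C) then rejoins the route at 14.

## Further compounds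

F1 | step 7 | (2E)-1-[4,6-bis(benzyloxy)-2-hydroxy-3-(2-methylbut-3-en-2-yl)phenyl]-3-[4-(benzyloxy)phenyl]prop-2-en-1-one | C=CC(C)(C)c1c(O)c(C(=O)/C=C/c2ccc(OCc3ccccc3)cc2)c(OCc2ccccc2)cc1OCc1ccccc1
F0 | step 1 | none | none
F2 | step 2 | 1-{4-[(3-methylbut-2-en-1-yl)oxy]-2,6-bis[(trimethylsilyl)oxy]phenyl}ethan-1-one | CC(=O)c1c(O[Si](C)(C)C)cc(OCC=C(C)C)cc1O[Si](C)(C)C
F3 | step 2 | 1-{3-(2-methylbut-3-en-2-yl)-2,4,6-tris[(trimethylsilyl)oxy]phenyl}ethan-1-one | CC(=O)c1c(O[Si](C)(C)C)cc(O[Si](C)(C)C)c(C(C)(C)C=C)c1O[Si](C)(C)C
F4 | step 3 | 1-[2-(benzyloxy)-6-hydroxy-4-(3-methylbut-2-en-1-yloxy)phenyl]ethan-1-one | CC(=O)c1c(O)cc(OCC=C(C)C)cc1OCc1ccccc1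
F5 | step 3 | 1-[6-(benzyloxy)-2,4-dihydroxy-3-(2-methylbut-3-en-2-yl)phenyl]ethan-1-one | CC(=O)c1c(O)c(C(C)(C)C=C)c(O)cc1OCc1ccccc1
F0 | step 4 | none | none
F6 | step 8 | 3-hydroxy-8-(2-methylbut-3-en-2-yl)-5,7-bis[(triethylsilyl)oxy]-2-{4-[(triethylsilyl)oxy]phenyl}-4H-chromen-4-one | C=CC(C)(C)c1c(O[Si](CC)(CC)CC)cc(O[Si](CC)(CC)CC)c2c(=O)c(O)c(-c3ccc(O[Si](CC)(CC)CC)cc3)oc12
A1 | alternative 1 | 2-acetyl-3,5-bis(methoxymethoxy)phenyl tert-butyl carbonate | CC(=O)c1c(OC(=O)OC(C)(C)C)cc(OCOC)cc1OCOC
A2 | alternative 1 | 3,5-bis(methoxymethoxy)-6-(propan-2-ylidene)cyclohexa-2,4-dien-1-one | CC(C)=C1C(=O)C=C(OCOC)C=C1OCOC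
A3 | alternative 1 | 3,5-bis(methoxymethoxy)-2-(2-methylbut-3-en-2-yl)phenol | C=CC(C)(C)c1c(O)cc(OCOC)cc1OCOC
A4 | alternative 2 | 4,6-bis(methoxymethoxy)-2-{1-[4-(methoxymethoxy)phenyl]-2-oxoethoxy}-3-(2-methylbut-3-en-2-yl)benzaldehyde (racemic) | C=CC(C)(C)c1c(OCOC)cc(OCOC)c(C=O)c1OC(C=O)c1ccc(OCOC)cc1
A5 | alternative 2 | 3-hydroxy-5,7-bis(methoxymethoxy)-2-[4-(methoxymethoxy)phenyl]-8-(2-methylbut-3-en-2-yl)chroman-4-one (mixture of diastereomers) | C=CC(C)(C)c1c(OCOC)cc(OCOC)c2c1OC(c1ccc(OCOC)cc1)C(O)C2=O
A6 | alternative 3 | 3,5-bis(methoxymethoxy)-2-(2-methylbut-3-en-2-yl)-6-(trimethylsilyl)phenyl trifluoromethanesulfonate | C=CC(C)(C)c1c(OCOC)cc(OCOC)c([Si](C)(C)C)c1OS(=O)(=O)C(F)(F)F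
A7 | alternative 3 | 3-[4-(methoxymethoxy)phenyl]prop-2-ynoic acid | COCOc1ccc(C#CC(=O)O)cc1
A8 | alternative 3 | 4,6-bis(methoxymethoxy)-3-(2-methylbut-3-en-2-yl)-1,2-didehydrobenzene | C=CC(C)(C)C1=C(OCOC)C=C(OCOC)C#C1
A9 | alternative 3 | 1-[2-hydroxy-4,6-bis(methoxymethoxy)-3-(2-methylbut-3-en-2-yl)phenyl]-3-[4-(methoxymethoxy)phenyl]prop-2-yn-1-one | C=CC(C)(C)c1c(OCOC)cc(OCOC)c(C(=O)C#Cc2ccc(OCOC)cc2)c1O
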